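**Retrosynthetic overview**
- The target is opened from an all-cis 2,5-diaryl-3,4-dimethyloxolane by hydrogenolysis of both ring benzylic C–O bonds; the oxolane comes from syn-hydrogenation of a cis-2-aryl-3-methyl-2,3-dihydrofuran.
- The dihydrofuran comes from a γ-keto aldehyde by aryl Grignard addition (guaiacyl ring) and cyclodehydration, which erases the stereocentre beside the ketone.
- Key bond: the central CH(CH3)–CH(CH3) bond, made between two carbonyl α-carbons. Propanal reacts as a chiral enamine and an α-bromo propiophenone as an α-keto radical (enolonium-type partner); the catalyst sets the first methyl stereocentre.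
- The α-bromo ketone comes from propiosyringone by O-benzylation and α-bromination.
- Ring order: both benzene rings are bought; the only ring made is the five-membered oxygen ring, closed in step 4 and opened again in step 5.

Assumption: propiosyringone, propanal, 1-(benzyloxy)-4-bromo-2-methoxybenzene and the D-alanine-derived (2S,5R)-imidazolidinone salt are taken as purchasable; catalyst preparation is not counted.

**Step 1**
Reactants: 1 1-(4-hydroxy-3,5-dimethoxyphenyl)propan-1-one
Product: 2 1-[4-(benzyloxy)-3,5-dimethoxyphenyl]propan-1-one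
Conditions: BnBr (1.2 equiv), K2CO3 (2 equiv), DMF, 60 °C
Reagents that add atoms: benzyl bromide, BrCc1ccccc1
Why: Williamson etherification, in which the phenoxide formed with K2CO3 displaces bromide from benzyl bromide (SN2); benzyl is chosen because it is removed in the final hydrogenation without an extra step, and no stereocentre is formed.

**Step 2**
Reactants: 2 1-[4-(benzyloxy)-3,5-dimethoxyphenyl]propan-1-one
Product: 3 1-[4-(benzyloxy)-3,5-dimethoxyphenyl]-2-bromopropan-1-one (racemic)
Conditions: CuBr2 (2.1 equiv), EtOAc/CHCl3 (1:1), reflux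
Reagents that add atoms: copper dibromide (CuBr2), Br[Cu]Br
Why: α-Bromination of an aryl ethyl ketone with CuBr2 (King–Ostrum conditions) goes through the copper-bound enol and brominates only the CH2 beside the carbonyl, not the electron-rich ring; the new stereocentre is racemic, which is harmless because it becomes a planar radical in step 3.

**Step 3**
Reactants: 3 1-[4-(benzyloxy)-3,5-dimethoxyphenyl]-2-bromopropan-1-one; 4 propanal
Product: 5 (2S)-4-[4-(benzyloxy)-3,5-dimethoxyphenyl]-2,3-dimethyl-4-oxobutanal (both C3 epimers, about 1:1)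
Conditions: Ru(bpy)3Cl2 (0.5 mol%), (2S,5R)-2-tert-butyl-3,5-dimethylimidazolidin-4-one·CF3SO3H (20 mol%), 2,6-lutidine (2 equiv), propanal (3 equiv), DMF, blue LEDs, 23 °C, degassed
Reagents that add atoms: none
Why: Proposed new method: the reduced photocatalyst Ru(bpy)3+ cleaves the C–Br bond of 3 to an electrophilic secondary α-keto radical (a ketone α-carbon, normally a nucleophile, reacting as an enolonium-type partner), which adds to the E-enamine of propanal on the Re face left open by the 5-methyl group of the (2S,5R)-imidazolidinone; oxidation of the resulting α-amino radical by photoexcited Ru(bpy)3Cl2 and hydrolysis release 5 with C2 set as S under catalyst control (about 90% ee expected), while C3 forms unselectively and is left so on purpose because step 4 makes it planar; the closest known reaction type is the photoredox organocatalytic α-alkylation of aldehydes with primary phenacyl bromides and bromomalonates, extended here to a secondary α-bromo aryl ketone.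

**Step 4**
Reactants: 5 (2S)-4-[4-(benzyloxy)-3,5-dimethoxyphenyl]-2,3-dimethyl-4-oxobutanal; 6 1-(benzyloxy)-4-bromo-2-methoxybenzene
Product: 9 (2R,3S)-2-[4-(benzyloxy)-3-methoxyphenyl]-5-[4-(benzyloxy)-3,5-dimethoxyphenyl]-3,4-dimethyl-2,3-dihydrofuran, via aryl Grignard reagent 7 (not isolated), via hydroxy ketone 8 (not isolated)
Conditions: 6, Mg, THF, rt; then 5, THF, −78 °C; aq NH4Cl; then pyridinium p-toluenesulfonate (10 mol%), 4 Å MS, PhMe, 50 °C; chromatography on Et3N-washed SiO2 to remove the minor 2,3-trans isomer
Reagents that add atoms: none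
Why: Grignard addition followed by acid-catalysed cyclodehydration: the aryl Grignard reagent adds to the aldehyde far faster than to the hindered, electron-rich aryl ketone and, by the Felkin–Anh model, anti to the large ketone-bearing branch, which sets the carbinol carbon as R (syn to the methyl group); the γ-hydroxy ketone then closes through its hemiketal and loses water to the conjugated 2,3-dihydrofuran, in which the carbon beside the former ketone is sp2, so both epimers of 5 converge on one compound with aryl and methyl cis.

**Step 5**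
Reactants: 9 (2R,3S)-2-[4-(benzyloxy)-3-methoxyphenyl]-5-[4-(benzyloxy)-3,5-dimethoxyphenyl]-3,4-dimethyl-2,3-dihydrofuran
Product: 11 4-[(2S,3R)-4-(4-hydroxy-3-methoxyphenyl)-2,3-dimethylbutyl]-2,6-dimethoxyphenol, via all-cis oxolane bisphenol 10 (not isolated)
Conditions: H2 (3 atm), 10% Pd/C, EtOAc, rt; then AcOH, HClO4 (cat.), H2 (4 atm), 40 °C
Reagents that add atoms: none
Why: Heterogeneous syn-hydrogenation followed by benzylic hydrogenolysis: H2 is delivered on Pd to the ring face opposite the cis 2-aryl and 3-methyl groups, which sets C4 (and C5) and gives the all-cis oxolane, the same facial course as the classical hydrogenation of 2,5-diaryl-3,4-dimethylfurans; the benzyl ethers fall off in the neutral stage, and under acid the two ring benzylic C–O bonds are cleaved without touching the methyl-bearing carbons, so the cis-3,4-dimethyl oxolane opens to the (2S,3R)-butane.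

**Compound list**
1 | 1-(4-hydroxy-3,5-dimethoxyphenyl)propan-1-one (propiosyringone) | CCC(=O)c1cc(OC)c(O)c(OC)c1 | starting material
2 | 1-[4-(benzyloxy)-3,5-dimethoxyphenyl]propan-1-one | CCC(=O)c1cc(OC)c(OCc2ccccc2)c(OC)c1 | intermediate
3 | 1-[4-(benzyloxy)-3,5-dimethoxyphenyl]-2-bromopropan-1-one (racemic) | CC(Br)C(=O)c1cc(OC)c(OCc2ccccc2)c(OC)c1 | intermediate
4 | propanal | CCC=O | starting material
5 | (2S)-4-[4-(benzyloxy)-3,5-dimethoxyphenyl]-2,3-dimethyl-4-oxobutanal (both C3 epimers) | O=C[C@@H](C)C(C)C(=O)c1cc(OC)c(OCc2ccccc2)c(OC)c1 | intermediate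
6 | 1-(benzyloxy)-4-bromo-2-methoxybenzene | COc1cc(Br)ccc1OCc1ccccc1 | starting material
7 | [4-(benzyloxy)-3-methoxyphenyl]magnesium bromide | COc1cc([Mg]Br)ccc1OCc1ccccc1 | intermediate
8 | (3S,4R)-4-[4-(benzyloxy)-3-methoxyphenyl]-1-[4-(benzyloxy)-3,5-dimethoxyphenyl]-4-hydroxy-2,3-dimethylbutan-1-one (both C2 epimers) | COc1cc(ccc1OCc1ccccc1)[C@H](O)[C@@H](C)C(C)C(=O)c1cc(OC)c(OCc2ccccc2)c(OC)c1 | intermediate
9 | (2R,3S)-2-[4-(benzyloxy)-3-methoxyphenyl]-5-[4-(benzyloxy)-3,5-dimethoxyphenyl]-3,4-dimethyl-2,3-dihydrofuran | COc1cc(ccc1OCc1ccccc1)[C@@H]1OC(=C(C)[C@@H]1C)c1cc(OC)c(OCc2ccccc2)c(OC)c1 | intermediate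
10 | (2R,3S,4R,5S)-2-(4-hydroxy-3-methoxyphenyl)-5-(4-hydroxy-3,5-dimethoxyphenyl)-3,4-dimethyloxolane (all-cis) | COc1cc(ccc1O)[C@@H]1O[C@H](c2cc(OC)c(O)c(OC)c2)[C@H](C)[C@@H]1C | intermediate
11 | 4-[(2S,3R)-4-(4-hydroxy-3-methoxyphenyl)-2,3-dimethylbutyl]-2,6-dimethoxyphenol | COc1cc(C[C@@H](C)[C@@H](C)Cc2cc(OC)c(O)c(OC)c2)ccc1O | target

**Step count**
Total steps: 5. Longest linear sequence: 5 steps (1 → 2 → 3 → 5 → 9 → 11).

**Steps most likely to fail, with fallbacks**

Step 3 (secondary α-keto radical may add slowly, eliminate HBr, or give low ee). The fallback sets out from 2 and comes back at 5. Ketone 2 is silylated (TBSOTf, Et3N, CH2Cl2, 0 °C) to the silyl enol ether tert-butyl({(1Z)-1-[4-(benzyloxy)-3,5-dimethoxyphenyl]prop-1-en-1-yl}oxy)dimethylsilane F1. F1 is coupled with propanal 4 by organo-SOMO catalysis: (2R,5R)-5-benzyl-2-tert-butyl-3-methylimidazolidin-4-one trifluoroacetate (20 mol%), (NH4)2Ce(NO3)6 (2 equiv), 2,6-di-tert-butylpyridine, H2O, acetone, −20 °C. Here the reversed polarity sits on the other partner: the oxidised enamine radical cation is the electrophilic α-carbon and the enol silane the nucleophile. The 5R substituent again shields the Si face, so (2S)-5 results.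

Step 4 (Felkin selectivity of the Grignard addition may be modest, giving too much 2,3-trans dihydrofuran). The fallback sets out from 5 and comes back at 8, which is cyclodehydrated to 9 as before. [4-(Benzyloxy)-3-methoxyphenyl]boronic acid F2 (bought, or made from 6 by Br–Li exchange and B(OiPr)3) is transmetallated with Et2Zn. The resulting arylzinc is added to 5 under control of a chiral amino alcohol ligand (3-exo-morpholinoisoborneol, enantiomer matched with the Felkin preference, toluene, 0 °C). The carbinol configuration is then set by the catalyst and no longer by the substrate alone.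

Step 5 (the ring C–O bond may cleave before the alkene is saturated, or acid may scramble the methyl centres through benzylic cations, lowering the diastereomer ratio). The fallback sets out from 9 and comes back at 11. Compound 9 is hydrogenated over Rh/Al2O3 (H2 3 atm, EtOAc, rt), which saturates the enol ether but does not cleave benzylic C–O bonds. This gives isolable (2R,3S,4R,5S)-2-[4-(benzyloxy)-3-methoxyphenyl]-5-[4-(benzyloxy)-3,5-dimethoxyphenyl]-3,4-dimethyloxolane F3, which is purified by crystallisation (this also upgrades ee). F3 is then opened by dissolving-metal reduction (Na, liquid NH3, THF, −78 °C), which cuts both ring benzylic C–O bonds and both benzyl ethers by electron transfer, without cationic intermediates.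

**Further compounds**
F1 | step 3 | tert-butyl({(1Z)-1-[4-(benzyloxy)-3,5-dimethoxyphenyl]prop-1-en-1-yl}oxy)dimethylsilane | C/C=C(\O[Si](C)(C)C(C)(C)C)c1cc(OC)c(OCc2ccccc2)c(OC)c1
F2 | step 4 | [4-(benzyloxy)-3-methoxyphenyl]boronic acid | COc1cc(B(O)O)ccc1OCc1ccccc1
F3 | step 5 | (2R,3S,4R,5S)-2-[4-(benzyloxy)-3-methoxyphenyl]-5-[4-(benzyloxy)-3,5-dimethoxyphenyl]-3,4-dimethyloxolane | COc1cc(ccc1OCc1ccccc1)[C@@H]1O[C@H](c2cc(OC)c(OCc3ccccc3)c(OC)c2)[C@H](C)[C@@H]1C
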